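**Retrosynthetic overview**

1. Target 17 ⇐ its 5,7-bis(MOM) ether 15 (non-protic acetal cleavage); 15 ⇐ arylboronic acid 12 + chromone 14 by cutting C2–C1' (rhodium-catalysed asymmetric 1,4-arylation, which also sets C2).
2. Enabling feature: with ring C at the chromone oxidation level, C2 is the β-carbon of the vinylogous ester O1–C2=C3–C4=O; C1' of ring B lies para to the OMe between two unsubstituted CH positions (C2', C6'), so it can carry an unhindered boronic acid.
3. 12 ⇐ aryl bromide 9 (Br → Li → B); the (E)-diene comes from the CHO of 7 (Horner–Wadsworth–Emmons); the prenyl group comes from an allyl group (cross-metathesis) placed by Claisen rearrangement on 5-bromosalicylaldehyde 1.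
4. 14 ⇐ commercial 5,7-dihydroxychromone 13 (bis-MOM protection).
5. Ring order: no ring is built; ring B is bought as 1, rings A and C as 13, and ring C is only taken down to the chromanone in the key step.

Key step: step 8

Remark (assumption): the (S)-configured biaryl bisphosphine is taken to show on chromone 14 the facial sense it shows on 2-cyclohexenone (aryl to the Re face of C2, giving 2S); if a model run showed the opposite sense, the (R)-ligand would be used.

Step 1
Reactants: 1 5-bromo-2-hydroxybenzaldehyde; 2 allyl bromide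
Product: 3 2-(allyloxy)-5-bromobenzaldehyde
Conditions: K2CO3, DMF, rt
Reagents that add atoms: none
Why: Williamson ether synthesis: the acidic, aldehyde-conjugated phenoxide should be O-allylated cleanly by the reactive allylic bromide.

Step 2
Reactants: 3 2-(allyloxy)-5-bromobenzaldehyde
Product: 4 3-allyl-5-bromo-2-hydroxybenzaldehyde
Conditions: neat (or N,N-diethylaniline), 190–200 °C, Ar
Reagents that add atoms: none
Why: aromatic Claisen rearrangement: the [3,3] shift can only deliver the allyl group to the single free ortho carbon (the other ortho carbon carries CHO, the para carbon Br), and tautomerisation should return the phenol.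

Step 3
Reactants: 4 3-allyl-5-bromo-2-hydroxybenzaldehyde
Product: 5 3-allyl-5-bromo-2-methoxybenzaldehyde
Conditions: MeI, K2CO3, DMF, rt
Reagents that add atoms: iodomethane, CI
Why: Williamson O-methylation of the hydrogen-bonded phenol should be straightforward and fixes the 4'-OMe of ring B.

Step 4
Reactants: 5 3-allyl-5-bromo-2-methoxybenzaldehyde; 6 2-methyl-2-butene
Product: 7 5-bromo-2-methoxy-3-(3-methylbut-2-en-1-yl)benzaldehyde
Conditions: second-generation Grubbs catalyst RuCl2(=CHPh)(PCy3)(H2IMes) (3 mol %), 2-methyl-2-butene (excess)/CH2Cl2, 35 °C, sealed vessel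
Reagents that add atoms: none
Why: olefin cross-metathesis of a terminal allylarene with excess 2-methyl-2-butene is the standard way to a prenylarene, and the trisubstituted product should not re-enter metathesis.

Step 5
Reactants: 7 5-bromo-2-methoxy-3-(3-methylbut-2-en-1-yl)benzaldehyde; 8 diethyl (2-methylallyl)phosphonate
Product: 9 5-bromo-2-methoxy-1-[(1E)-3-methylbuta-1,3-dien-1-yl]-3-(3-methylbut-2-en-1-yl)benzene
Conditions: 8, KOt-Bu, THF, −20 °C; then 7, −20 °C → rt
Reagents that add atoms: none
Why: Horner–Wadsworth–Emmons olefination of a non-enolisable aryl aldehyde with an allylic phosphonate anion should give the conjugated diene with E geometry at the new C=C bond, since the elimination is under thermodynamic control.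

Step 6
Reactants: 9 5-bromo-2-methoxy-1-[(1E)-3-methylbuta-1,3-dien-1-yl]-3-(3-methylbut-2-en-1-yl)benzene
Product: 12 [4-methoxy-3-[(1E)-3-methylbuta-1,3-dien-1-yl]-5-(3-methylbut-2-en-1-yl)phenyl]boronic acid, via aryllithium 10 (not isolated), via lithium aryltriisopropoxyborate 11 (not isolated)
Conditions: B(Oi-Pr)3 (1.5 equiv) present, n-BuLi (1.1 equiv) added, THF/toluene, −78 °C; then aq. HCl to pH 5, 0 °C, short contact
Reagents that add atoms: triisopropyl borate, CC(C)OB(OC(C)C)OC(C)C; water, O
Why: bromine–lithium exchange with in-situ borate trapping: exchange at −78 °C should outrun attack of n-BuLi on the hindered borate or on the diene, the aryllithium is captured as it forms, and mild hydrolysis should free the boronic acid.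

Step 7
Reactants: 13 5,7-dihydroxy-4H-chromen-4-one
Product: 14 5,7-bis(methoxymethoxy)-4H-chromen-4-one
Conditions: NaH (2.5 equiv), MOMCl (2.5 equiv), DMF, 0 °C → rt
Reagents that add atoms: chloromethyl methyl ether (MOMCl), COCCl
Why: O-alkylation of both phenoxides (NaH is needed for the hydrogen-bonded 5-OH) masks the acidic 7-OH and the chelating 5-OH/C4=O pair, which would otherwise bind rhodium and deactivate the enone.

Step 8
Reactants: 12 [4-methoxy-3-[(1E)-3-methylbuta-1,3-dien-1-yl]-5-(3-methylbut-2-en-1-yl)phenyl]boronic acid; 14 5,7-bis(methoxymethoxy)-4H-chromen-4-one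
Product: 15 (2S)-5,7-bis(methoxymethoxy)-2-[4-methoxy-3-[(1E)-3-methylbuta-1,3-dien-1-yl]-5-(3-methylbut-2-en-1-yl)phenyl]-2,3-dihydro-4H-chromen-4-one
Conditions: 12 (1.5 equiv), [RhCl(C2H4)2]2 (2.5 mol %), (S)-MeO-F12-BIPHEP [(S)-2,2'-bis[bis(3,4,5-trifluorophenyl)phosphino]-6,6'-dimethoxy-1,1'-biphenyl] (5.5 mol %), KOH (10 mol %), toluene/H2O 10:1, 40 °C
Reagents that add atoms: none
Why: Hayashi–Miyaura asymmetric 1,4-addition: boronic acid 12 transmetalates to the hydroxo complex of monovalent rhodium carrying the (S)-bisphosphine, the aryl–rhodium species binds the C2=C3 bond of 14 and inserts it so that C1' bonds to C2, and water hydrolyses the resulting oxa-π-allyl (enolate) rhodium to ketone 15 while regenerating Rh–OH. The closest known reaction type is the rhodium/chiral bisphosphine-catalysed addition of arylboronic acids to chromones to give 2-arylchroman-4-ones. No ring is closed; ring C is only taken from the chromone to the chromanone level. The single new stereocentre C2 is set under catalyst control, the ligand directing the aryl group to the Re face of C2 (O1 > C3 > H) and hence to 2S. The step needs 1,4- rather than 1,2-addition, insertion into the chromone rather than into the diene or prenyl C=C bonds of 12, and little protodeboronation. These should be secured by the polarised vinylogous ester (the nucleophilic aryl–rhodium prefers it to unactivated alkenes), by the electron-poor chelating bisphosphine that speeds enone insertion and is not displaced by the substrate diene, by the two free ortho CH positions next to boron, and by the MOM groups that keep the 5-O/C4=O pair from chelating rhodium.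

Step 9
Reactants: 15 (2S)-5,7-bis(methoxymethoxy)-2-[4-methoxy-3-[(1E)-3-methylbuta-1,3-dien-1-yl]-5-(3-methylbut-2-en-1-yl)phenyl]-2,3-dihydro-4H-chromen-4-one
Product: 17 (2S)-5,7-dihydroxy-2-[4-methoxy-3-[(1E)-3-methylbuta-1,3-dien-1-yl]-5-(3-methylbut-2-en-1-yl)phenyl]-2,3-dihydro-4H-chromen-4-one, via bis(trimethylsilyl) ether 16 (not isolated)
Conditions: TMSOTf (6 equiv), 2,2'-bipyridyl (9 equiv), CH3CN, 0 °C → rt; then H2O, rt
Reagents that add atoms: trimethylsilyl trifluoromethanesulfonate, C[Si](C)(C)OS(=O)(=O)C(F)(F)F (its silyl groups stand only in intermediate 16)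
Why: silyl triflate/2,2'-bipyridyl cleavage of aromatic MOM ethers: the buffered silyl triflate should turn each ArO–CH2OMe into ArO–SiMe3 without free protic acid or base, so the acid-labile aryl diene, the prenyl group and the base-labile C2 stereocentre should stay untouched, and water then hydrolyses the labile aryl silyl ethers.

**Compound list**

1 | 5-bromo-2-hydroxybenzaldehyde (5-bromosalicylaldehyde) | O=Cc1cc(Br)ccc1O | starting material
2 | allyl bromide | C=CCBr | starting material
3 | 2-(allyloxy)-5-bromobenzaldehyde | O=Cc1cc(Br)ccc1OCC=C | intermediate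
4 | 3-allyl-5-bromo-2-hydroxybenzaldehyde | O=Cc1cc(Br)cc(CC=C)c1O | intermediate
5 | 3-allyl-5-bromo-2-methoxybenzaldehyde | O=Cc1cc(Br)cc(CC=C)c1OC | intermediate
6 | 2-methyl-2-butene | CC=C(C)C | starting material
7 | 5-bromo-2-methoxy-3-(3-methylbut-2-en-1-yl)benzaldehyde | O=Cc1cc(Br)cc(CC=C(C)C)c1OC | intermediate
8 | diethyl (2-methylallyl)phosphonate | C=C(C)CP(=O)(OCC)OCC | starting material
9 | 5-bromo-2-methoxy-1-[(1E)-3-methylbuta-1,3-dien-1-yl]-3-(3-methylbut-2-en-1-yl)benzene | C=C(C)/C=C/c1cc(Br)cc(CC=C(C)C)c1OC | intermediate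
10 | [4-methoxy-3-[(1E)-3-methylbuta-1,3-dien-1-yl]-5-(3-methylbut-2-en-1-yl)phenyl]lithium (not isolated) | C=C(C)/C=C/c1cc([Li])cc(CC=C(C)C)c1OC | intermediate
11 | lithium triisopropoxy[4-methoxy-3-[(1E)-3-methylbuta-1,3-dien-1-yl]-5-(3-methylbut-2-en-1-yl)phenyl]borate (not isolated) | C=C(C)/C=C/c1cc([B-](OC(C)C)(OC(C)C)OC(C)C)cc(CC=C(C)C)c1OC.[Li+] | intermediate
12 | [4-methoxy-3-[(1E)-3-methylbuta-1,3-dien-1-yl]-5-(3-methylbut-2-en-1-yl)phenyl]boronic acid | C=C(C)/C=C/c1cc(B(O)O)cc(CC=C(C)C)c1OC | intermediate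
13 | 5,7-dihydroxy-4H-chromen-4-one (5,7-dihydroxychromone) | O=c1ccoc2cc(O)cc(O)c12 | starting material
14 | 5,7-bis(methoxymethoxy)-4H-chromen-4-one | O=c1ccoc2cc(OCOC)cc(OCOC)c12 | intermediate
15 | (2S)-5,7-bis(methoxymethoxy)-2-[4-methoxy-3-[(1E)-3-methylbuta-1,3-dien-1-yl]-5-(3-methylbut-2-en-1-yl)phenyl]-2,3-dihydro-4H-chromen-4-one | C=C(C)/C=C/c1cc([C@@H]2CC(=O)c3c(OCOC)cc(OCOC)cc3O2)cc(CC=C(C)C)c1OC | intermediate
16 | (2S)-2-[4-methoxy-3-[(1E)-3-methylbuta-1,3-dien-1-yl]-5-(3-methylbut-2-en-1-yl)phenyl]-5,7-bis(trimethylsilyloxy)-2,3-dihydro-4H-chromen-4-one (not isolated) | C=C(C)/C=C/c1cc([C@@H]2CC(=O)c3c(O[Si](C)(C)C)cc(O[Si](C)(C)C)cc3O2)cc(CC=C(C)C)c1OC | intermediate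
17 | (2S)-5,7-dihydroxy-2-[4-methoxy-3-[(1E)-3-methylbuta-1,3-dien-1-yl]-5-(3-methylbut-2-en-1-yl)phenyl]-2,3-dihydro-4H-chromen-4-one | C=C(C)/C=C/c1cc([C@@H]2CC(=O)c3c(O)cc(O)cc3O2)cc(CC=C(C)C)c1OC | target

**Step count**

Total steps: 9 (steps 1–6 for the ring B fragment, step 7 for the chromone, steps 8 and 9 after convergence).
Longest linear sequence: 8 steps (1 → 17 through steps 1–6, 8, 9).

**Three steps most likely to fail**

Step 8 (key step). What may go wrong: insertion of the aryl–rhodium species into the 1,3-diene of a second molecule of 12, binding of that diene to rhodium so that turnover stalls, and protodeboronation of the electron-rich boronic acid outpacing a slow insertion into the electron-rich chromone. Fallback: the same union is run before the diene exists, with the diene carried as a tertiary allylic alcohol. It sets out from 7. Wittig olefination with ethyl (triphenylphosphoranylidene)acetate (toluene, 80 °C) should give ethyl (2E)-3-[5-bromo-2-methoxy-3-(3-methylbut-2-en-1-yl)phenyl]prop-2-enoate F1. Double addition of MeMgBr (THF, 0 °C) should give (3E)-4-[5-bromo-2-methoxy-3-(3-methylbut-2-en-1-yl)phenyl]-2-methylbut-3-en-2-ol F2. Bromine–lithium exchange (n-BuLi, 2.2 equiv, B(Oi-Pr)3, THF, −78 °C; aqueous work-up) should give [3-[(1E)-3-hydroxy-3-methylbut-1-en-1-yl]-4-methoxy-5-(3-methylbut-2-en-1-yl)phenyl]boronic acid F3. Its 1,4-addition to 14 under the conditions of step 8 should give (2S)-2-[3-[(1E)-3-hydroxy-3-methylbut-1-en-1-yl]-4-methoxy-5-(3-methylbut-2-en-1-yl)phenyl]-5,7-bis(methoxymethoxy)-2,3-dihydro-4H-chromen-4-one F4. Dehydration with the Burgess reagent (toluene, 50 °C), which can only eliminate toward a methyl group, comes back to the route at 15.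

Step 9. What may go wrong: Lewis-acid-triggered cationic reaction (oligomerisation or addition) at the aryl diene or the prenyl group, and incomplete cleavage of the less labile 7-O acetal. Fallback: silyl instead of acetal protection, cleaved by fluoride. It sets out from 13 and uses 12. Silylation of 13 (TBSOTf, 2,6-lutidine, CH2Cl2, 0 °C → rt) should give 5,7-bis(tert-butyldimethylsilyloxy)-4H-chromen-4-one F5. The 1,4-addition of 12 under the conditions of step 8 (without added KOH, with the preformed hydroxo-rhodium bisphosphine complex) should give (2S)-5,7-bis(tert-butyldimethylsilyloxy)-2-[4-methoxy-3-[(1E)-3-methylbuta-1,3-dien-1-yl]-5-(3-methylbut-2-en-1-yl)phenyl]-2,3-dihydro-4H-chromen-4-one F6. Et3N·3HF in THF at 0 °C then comes back to the route at 17.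

Step 6. What may go wrong: carbolithiation or anionic oligomerisation of the aryl diene by n-BuLi or by aryllithium 10, and butylation of the borate competing with the exchange. Fallback: boron is introduced by palladium catalysis before the diene is made. It sets out from 7. Miyaura borylation (PdCl2(dppf), bis(pinacolato)diboron, KOAc, dioxane, 80 °C) should give 2-methoxy-3-(3-methylbut-2-en-1-yl)-5-(4,4,5,5-tetramethyl-1,3,2-dioxaborolan-2-yl)benzaldehyde F7. Horner–Wadsworth–Emmons olefination with 8 (KOt-Bu, THF) should give 2-[4-methoxy-3-[(1E)-3-methylbuta-1,3-dien-1-yl]-5-(3-methylbut-2-en-1-yl)phenyl]-4,4,5,5-tetramethyl-1,3,2-dioxaborolane F8. Oxidative removal of pinacol (NaIO4, NH4OAc, acetone/H2O, rt) comes back to the route at 12.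

**Further compounds**

F1 | step 8 | ethyl (2E)-3-[5-bromo-2-methoxy-3-(3-methylbut-2-en-1-yl)phenyl]prop-2-enoate | CCOC(=O)/C=C/c1cc(Br)cc(CC=C(C)C)c1OC
F2 | step 8 | (3E)-4-[5-bromo-2-methoxy-3-(3-methylbut-2-en-1-yl)phenyl]-2-methylbut-3-en-2-ol | CC(C)(O)/C=C/c1cc(Br)cc(CC=C(C)C)c1OC
F3 | step 8 | [3-[(1E)-3-hydroxy-3-methylbut-1-en-1-yl]-4-methoxy-5-(3-methylbut-2-en-1-yl)phenyl]boronic acid | CC(C)(O)/C=C/c1cc(B(O)O)cc(CC=C(C)C)c1OC
F4 | step 8 | (2S)-2-[3-[(1E)-3-hydroxy-3-methylbut-1-en-1-yl]-4-methoxy-5-(3-methylbut-2-en-1-yl)phenyl]-5,7-bis(methoxymethoxy)-2,3-dihydro-4H-chromen-4-one | CC(C)(O)/C=C/c1cc([C@@H]2CC(=O)c3c(OCOC)cc(OCOC)cc3O2)cc(CC=C(C)C)c1OC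
F5 | step 9 | 5,7-bis(tert-butyldimethylsilyloxy)-4H-chromen-4-one | O=c1ccoc2cc(O[Si](C)(C)C(C)(C)C)cc(O[Si](C)(C)C(C)(C)C)c12
F6 | step 9 | (2S)-5,7-bis(tert-butyldimethylsilyloxy)-2-[4-methoxy-3-[(1E)-3-methylbuta-1,3-dien-1-yl]-5-(3-methylbut-2-en-1-yl)phenyl]-2,3-dihydro-4H-chromen-4-one | C=C(C)/C=C/c1cc([C@@H]2CC(=O)c3c(O[Si](C)(C)C(C)(C)C)cc(O[Si](C)(C)C(C)(C)C)cc3O2)cc(CC=C(C)C)c1OC
F7 | step 6 | 2-methoxy-3-(3-methylbut-2-en-1-yl)-5-(4,4,5,5-tetramethyl-1,3,2-dioxaborolan-2-yl)benzaldehyde | O=Cc1cc(B2OC(C)(C)C(C)(C)O2)cc(CC=C(C)C)c1OC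
F8 | step 6 | 2-[4-methoxy-3-[(1E)-3-methylbuta-1,3-dien-1-yl]-5-(3-methylbut-2-en-1-yl)phenyl]-4,4,5,5-tetramethyl-1,3,2-dioxaborolane | C=C(C)/C=C/c1cc(B2OC(C)(C)C(C)(C)O2)cc(CC=C(C)C)c1OC
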